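**Plan**

1. Retrosynthesis: the pyran bond O3′–C2″ is cut first (oxa-6π closure of a C2′-prenyl ortho-quinone methide, leading back to catechol 17). Next comes the C3–C1′ bond between chromone and ring B (Suzuki coupling of iodochromone 15 with boronate 11). Last are C2′–C4″ (aromatic Claisen rearrangement from an O3′ 1,1-dimethylallyl ether) and the pyranone C2 with its O1–C2 bond (enaminone iodocyclisation).
2. Enabling feature: in ring B the pyran oxygen O3′ lies between C4′, which carries the free hydroxyl, and C2′, which carries the pyran carbon C4″. This is the pattern left when a 3′,4′-ortho-quinone with a prenyl group on C2′ closes onto O3′.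
3. Forward order: ring B is prepared first (O3′ by Dakin-type oxidation, the C2′ prenyl group by Claisen rearrangement, boron at C1′). The pyranone ring C is closed on ring A, the halves are joined at C3–C1′, the acetals are removed, and the pyran ring is closed last.
4. Stereochemistry: the target has no stereocentre. The only stereochemical element on the way is the Z geometry of the transient quinone methide, which is reached by reversible proton transfer.

Key step: step 13

Remark on the chemistry: ring B atoms are primed (C1′ is bonded to C3 of the chromone); the pyran atoms are O3′, C2″ (CMe2), C3″ and C4″ (on C2′); MOM = methoxymethyl. Compounds 1, 5 and 12 are assumed to be purchased.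

**Route**

Step 1
Reactants: 1 5-bromo-2-hydroxy-3-methoxybenzaldehyde
Product: 2 5-bromo-3-methoxy-2-(methoxymethoxy)benzaldehyde
Conditions: MOMCl, iPr2NEt, CH2Cl2, 0 °C → rt
Reagents that add atoms: chloromethyl methyl ether (MOMCl), COCCl
Why: Williamson-type MOM protection masks the future O4′ before the aldehyde is oxidised, and the acetal should survive the basic, reductive, thermal and palladium-catalysed steps that follow.

Step 2
Reactants: 2 5-bromo-3-methoxy-2-(methoxymethoxy)benzaldehyde
Product: 4 5-bromo-3-methoxy-2-(methoxymethoxy)phenol, via aryl formate 3 (not isolated)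
Conditions: mCPBA, CH2Cl2, 0 °C → rt; aq NaHCO3 wash; then K2CO3 (cat.), MeOH, rt
Reagents that add atoms: 3-chloroperoxybenzoic acid (mCPBA), OOC(=O)c1cccc(Cl)c1
Why: In this Baeyer–Villiger (Dakin-type) oxidation the electron-rich aryl group with its ortho alkoxy substituent should migrate in preference to hydrogen, and methanolysis of the formate frees the future O3′ as the only phenol.

Step 3
Reactants: 4 5-bromo-3-methoxy-2-(methoxymethoxy)phenol; 5 3-chloro-3-methylbut-1-yne
Product: 6 5-bromo-1-methoxy-2-(methoxymethoxy)-3-(2-methylbut-3-yn-2-yloxy)benzene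
Conditions: CuCl2·2H2O (1 mol %), DBU, MeCN, 0 °C
Reagents that add atoms: none
Why: Copper-catalysed propargylic substitution of the tertiary chloride by the phenoxide is the standard entry to tertiary aryl propargyl ethers and runs well below the temperature at which the ether would rearrange.

Step 4
Reactants: 6 5-bromo-1-methoxy-2-(methoxymethoxy)-3-(2-methylbut-3-yn-2-yloxy)benzene
Product: 7 5-bromo-1-methoxy-2-(methoxymethoxy)-3-(2-methylbut-3-en-2-yloxy)benzene
Conditions: H2 (1 atm), Pd on CaCO3 poisoned with Pb(OAc)2 (Lindlar catalyst), quinoline, EtOAc, rt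
Reagents that add atoms: none
Why: Lindlar semihydrogenation should stop at the alkene and leave the aryl bromide and the acetal untouched, giving the 1,1-dimethylallyl ether needed for the sigmatropic shift.

Step 5
Reactants: 7 5-bromo-1-methoxy-2-(methoxymethoxy)-3-(2-methylbut-3-en-2-yloxy)benzene
Product: 9 3-bromo-5-methoxy-6-(methoxymethoxy)-2-(3-methylbut-2-enyl)phenol, via cyclohexadienone 8 (not isolated)
Conditions: N,N-diethylaniline, 150 °C
Reagents that add atoms: none
Why: In this aromatic Claisen rearrangement the [3,3] shift can only deliver the allyl unit to the single free ortho carbon (the future C2′), which inverts it to the 3-methylbut-2-enyl group, and the dienone then enolises to the phenol.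

Step 6
Reactants: 9 3-bromo-5-methoxy-6-(methoxymethoxy)-2-(3-methylbut-2-enyl)phenol
Product: 10 1-bromo-5-methoxy-3,4-bis(methoxymethoxy)-2-(3-methylbut-2-enyl)benzene
Conditions: MOMCl, iPr2NEt, DMAP (cat.), CH2Cl2, 0 → 40 °C
Reagents that add atoms: chloromethyl methyl ether (MOMCl), COCCl
Why: MOM protection of the newly freed phenol (Williamson-type O-alkylation) keeps O3′ away from the palladium chemistry and gives all three phenolic oxygens the same protecting group for a single later cleavage.

Step 7
Reactants: 10 1-bromo-5-methoxy-3,4-bis(methoxymethoxy)-2-(3-methylbut-2-enyl)benzene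
Product: 11 2-[5-methoxy-3,4-bis(methoxymethoxy)-2-(3-methylbut-2-enyl)phenyl]-4,4,5,5-tetramethyl-1,3,2-dioxaborolane
Conditions: B2pin2, Pd(dppf)Cl2·CH2Cl2 (5 mol %), KOAc, 1,4-dioxane, 90 °C
Reagents that add atoms: bis(pinacolato)diboron, CC1(C)OB(OC1(C)C)B1OC(C)(C)C(C)(C)O1
Why: Miyaura borylation converts electron-rich aryl bromides into pinacol boronates under weakly basic conditions that the acetals and the trisubstituted alkene tolerate.

Step 8
Reactants: 12 1-(2,4-dihydroxyphenyl)ethanone
Product: 13 1-[2-hydroxy-4-(methoxymethoxy)phenyl]ethanone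
Conditions: MOMCl (1.05 equiv), iPr2NEt, CH2Cl2, 0 °C
Reagents that add atoms: chloromethyl methyl ether (MOMCl), COCCl
Why: In this MOM protection only the 4-hydroxyl should react, because the 2-hydroxyl is held in a hydrogen bond to the ketone and is much less nucleophilic.

Step 9
Reactants: 13 1-[2-hydroxy-4-(methoxymethoxy)phenyl]ethanone
Product: 14 (E)-3-(dimethylamino)-1-[2-hydroxy-4-(methoxymethoxy)phenyl]prop-2-en-1-one
Conditions: Me2NCH(OMe)2, toluene, 100 °C
Reagents that add atoms: N,N-dimethylformamide dimethyl acetal, COC(OC)N(C)C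
Why: Condensation of the methyl ketone with the amide acetal (enaminone formation) adds the carbon that becomes C2 of the chromone and gives the thermodynamically preferred E enaminone.

Step 10
Reactants: 14 (E)-3-(dimethylamino)-1-[2-hydroxy-4-(methoxymethoxy)phenyl]prop-2-en-1-one
Product: 15 3-iodo-7-(methoxymethoxy)chromen-4-one
Conditions: I2, pyridine, CHCl3, rt
Reagents that add atoms: iodine, II
Why: In this Gammill-type iodocyclisation the enaminone is iodinated at its α-carbon, the phenol adds to the resulting iminium carbon, and loss of dimethylamine gives the 3-iodochromone.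

Step 11
Reactants: 11 2-[5-methoxy-3,4-bis(methoxymethoxy)-2-(3-methylbut-2-enyl)phenyl]-4,4,5,5-tetramethyl-1,3,2-dioxaborolane; 15 3-iodo-7-(methoxymethoxy)chromen-4-one
Product: 16 3-[5-methoxy-3,4-bis(methoxymethoxy)-2-(3-methylbut-2-enyl)phenyl]-7-(methoxymethoxy)chromen-4-one
Conditions: Pd(dppf)Cl2·CH2Cl2 (5 mol %), K2CO3, 1,4-dioxane/H2O (4:1), 80 °C
Reagents that add atoms: none
Why: Suzuki–Miyaura coupling of 3-iodochromones with arylboron reagents is the established way to form the C3–C1′ bond of isoflavones, and the trisubstituted prenyl alkene should not compete in Heck-type insertion.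

Step 12
Reactants: 16 3-[5-methoxy-3,4-bis(methoxymethoxy)-2-(3-methylbut-2-enyl)phenyl]-7-(methoxymethoxy)chromen-4-one
Product: 17 3-[3,4-dihydroxy-5-methoxy-2-(3-methylbut-2-enyl)phenyl]-7-hydroxychromen-4-one
Conditions: HCl (3 M aq), MeOH, 40 °C, under argon
Reagents that add atoms: none
Why: Acid-catalysed acetal cleavage in methanol removes all three MOM groups at once, a deprotection commonly used on prenylated polyphenols, and the mild temperature is chosen so that the C2′ prenyl alkene is not protonated.

Step 13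
Reactants: 17 3-[3,4-dihydroxy-5-methoxy-2-(3-methylbut-2-enyl)phenyl]-7-hydroxychromen-4-one
Product: 20 7-hydroxy-3-(8-hydroxy-7-methoxy-2,2-dimethyl-2H-chromen-5-yl)chromen-4-one (target CNP0338889.0), via ortho-quinone 18 (not isolated), via quinone methide 19 (not isolated)
Conditions: DDQ (1.0 equiv, slow addition), 1,4-dioxane, rt, then 50 °C
Reagents that add atoms: none
Why: DDQ removes two hydrogens from the electron-rich 3′,4′-catechol to give ortho-quinone 18, whose C4′ carbonyl is conjugated through C5′=C6′ and C1′=C2′ to the prenyl CH2 (C4″), so a proton moves from C4″ to O4′ and gives the Z ortho-quinone methide 19. In 19 the atoms O3′=C3′–C2′=C4″–C3″=C2″ form a 1-oxatriene, and thermal disrotatory 6π electrocyclisation makes the O3′–C2″ bond, closes the six-membered pyran and restores aromatic ring B with O4′ as a phenol. The closest known reactions are the DDQ dehydrogenative cyclisation of ortho-prenylphenols, prenylated isoflavones with free hydroxyls included, to 2,2-dimethyl-2H-chromenes and the isomerisation of prenylquinones to chromenols. No stereocentre is formed, and an E quinone methide can reach the reactive Z form by reversible proton transfer. Chemoselectivity should come from the catechol being far easier to oxidise than the 7-OH on the electron-poor chromone and from using one equivalent of DDQ, so that the product phenol is not oxidised again. Regioselectivity is built in, because only the C3′ carbonyl is bonded to C2′, so O3′ and not O4′ enters the ring.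

**Compound list**

1 | 5-bromo-2-hydroxy-3-methoxybenzaldehyde | COc1cc(Br)cc(C=O)c1O | starting material
2 | 5-bromo-3-methoxy-2-(methoxymethoxy)benzaldehyde | COCOc1c(OC)cc(Br)cc1C=O | intermediate
3 | [5-bromo-3-methoxy-2-(methoxymethoxy)phenyl] formate (not isolated) | COCOc1c(OC)cc(Br)cc1OC=O | intermediate
4 | 5-bromo-3-methoxy-2-(methoxymethoxy)phenol | COCOc1c(OC)cc(Br)cc1O | intermediate
5 | 3-chloro-3-methylbut-1-yne | CC(C)(Cl)C#C | starting material
6 | 5-bromo-1-methoxy-2-(methoxymethoxy)-3-(2-methylbut-3-yn-2-yloxy)benzene | COCOc1c(OC)cc(Br)cc1OC(C)(C)C#C | intermediate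
7 | 5-bromo-1-methoxy-2-(methoxymethoxy)-3-(2-methylbut-3-en-2-yloxy)benzene | COCOc1c(OC)cc(Br)cc1OC(C)(C)C=C | intermediate
8 | 5-bromo-3-methoxy-2-(methoxymethoxy)-6-(3-methylbut-2-enyl)cyclohexa-2,4-dien-1-one (racemic, not isolated) | COCOC1=C(OC)C=C(Br)C(CC=C(C)C)C1=O | intermediate
9 | 3-bromo-5-methoxy-6-(methoxymethoxy)-2-(3-methylbut-2-enyl)phenol | COCOc1c(OC)cc(Br)c(CC=C(C)C)c1O | intermediate
10 | 1-bromo-5-methoxy-3,4-bis(methoxymethoxy)-2-(3-methylbut-2-enyl)benzene | COCOc1c(OC)cc(Br)c(CC=C(C)C)c1OCOC | intermediate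
11 | 2-[5-methoxy-3,4-bis(methoxymethoxy)-2-(3-methylbut-2-enyl)phenyl]-4,4,5,5-tetramethyl-1,3,2-dioxaborolane | COCOc1c(OC)cc(B2OC(C)(C)C(C)(C)O2)c(CC=C(C)C)c1OCOC | intermediate
12 | 1-(2,4-dihydroxyphenyl)ethanone | CC(=O)c1ccc(O)cc1O | starting material
13 | 1-[2-hydroxy-4-(methoxymethoxy)phenyl]ethanone | CC(=O)c1ccc(OCOC)cc1O | intermediate
14 | (E)-3-(dimethylamino)-1-[2-hydroxy-4-(methoxymethoxy)phenyl]prop-2-en-1-one | CN(C)/C=C/C(=O)c1ccc(OCOC)cc1O | intermediate
15 | 3-iodo-7-(methoxymethoxy)chromen-4-one | COCOc1ccc2c(c1)occ(I)c2=O | intermediate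
16 | 3-[5-methoxy-3,4-bis(methoxymethoxy)-2-(3-methylbut-2-enyl)phenyl]-7-(methoxymethoxy)chromen-4-one | COCOc1ccc2c(c1)occ(-c1cc(OC)c(OCOC)c(OCOC)c1CC=C(C)C)c2=O | intermediate
17 | 3-[3,4-dihydroxy-5-methoxy-2-(3-methylbut-2-enyl)phenyl]-7-hydroxychromen-4-one | CC(C)=CCc1c(-c2coc3cc(O)ccc3c2=O)cc(OC)c(O)c1O | intermediate
18 | 7-hydroxy-3-[5-methoxy-2-(3-methylbut-2-enyl)-3,4-dioxocyclohexa-1,5-dien-1-yl]chromen-4-one (ortho-quinone, not isolated) | CC(C)=CCC1=C(c2coc3cc(O)ccc3c2=O)C=C(OC)C(=O)C1=O | intermediate
19 | 7-hydroxy-3-[(6Z)-4-hydroxy-3-methoxy-6-(3-methylbut-2-enylidene)-5-oxocyclohexa-1,3-dien-1-yl]chromen-4-one (ortho-quinone methide, not isolated) | CC(C)=C/C=C1\C(=O)C(O)=C(OC)C=C1c1coc2cc(O)ccc2c1=O | intermediate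
20 | 7-hydroxy-3-(8-hydroxy-7-methoxy-2,2-dimethyl-2H-chromen-5-yl)chromen-4-one | COc1cc(-c2coc3cc(O)ccc3c2=O)c2c(c1O)OC(C)(C)C=C2 | target

**Step count and risks**

Total step count: 13. Longest linear sequence: 10 steps (steps 1–7, 11, 12, 13); the ring A branch (steps 8–10) joins at step 11.

Steps most likely to fail:

1. **Step 13.** The ortho-quinone may be lost to dimerisation or nucleophilic addition before the proton shift, and the product phenol may be oxidised further. The fallback sets out from 6 and reaches the same O3′–C2″ bond by the same oxa-6π closure without an oxidant. Heating 6 in N,N-diethylaniline at 190 °C should trigger the aromatic propargyl Claisen cascade ([3,3] shift, enolisation, 1,5-hydrogen shift, electrocyclisation) and give 5-bromo-7-methoxy-8-(methoxymethoxy)-2,2-dimethyl-2H-chromene F1. Miyaura borylation as in step 7 would give 2-[7-methoxy-8-(methoxymethoxy)-2,2-dimethyl-2H-chromen-5-yl]-4,4,5,5-tetramethyl-1,3,2-dioxaborolane F2. Suzuki coupling with 15 as in step 11 would give 3-[7-methoxy-8-(methoxymethoxy)-2,2-dimethyl-2H-chromen-5-yl]-7-(methoxymethoxy)chromen-4-one F3. Cleavage of its two acetals with HCl in MeOH comes back to the route at 20.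

2. **Step 12.** Under acid the prenyl alkene may be protonated and captured by the neighbouring O3′ hydroxyl (chroman formation) while the acetals are being cleaved. The fallback sets out from 9 and unveils the phenols in two orthogonal stages, so that O3′ stays blocked while acid is present. Silylation of 9 (TBSOTf, 2,6-lutidine, CH2Cl2) would give tert-butyl-[3-bromo-5-methoxy-6-(methoxymethoxy)-2-(3-methylbut-2-enyl)phenoxy]dimethylsilane F4. Miyaura borylation would give tert-butyl-[3-methoxy-2-(methoxymethoxy)-6-(3-methylbut-2-enyl)-5-(4,4,5,5-tetramethyl-1,3,2-dioxaborolan-2-yl)phenoxy]dimethylsilane F5. Suzuki coupling with 15 would give 3-[3-(tert-butyldimethylsilyloxy)-5-methoxy-4-(methoxymethoxy)-2-(3-methylbut-2-enyl)phenyl]-7-(methoxymethoxy)chromen-4-one F6. HCl in MeOH should then remove only the two acetals and leave the hindered aryl silyl ether, giving 3-[3-(tert-butyldimethylsilyloxy)-4-hydroxy-5-methoxy-2-(3-methylbut-2-enyl)phenyl]-7-hydroxychromen-4-one F7. Buffered fluoride (TBAF, AcOH, THF, 0 °C) comes back to the route at 17.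

3. **Step 11.** The electron-rich, ortho-substituted boronate may protodeboronate, and the pyranone ring may be opened by aqueous base at C2. The fallback sets out from 10 and replaces the boron nucleophile by zinc under anhydrous, base-free conditions. Bromine–lithium exchange (n-BuLi, THF, −78 °C) and transmetalation with ZnCl2 would give chloro[5-methoxy-3,4-bis(methoxymethoxy)-2-(3-methylbut-2-enyl)phenyl]zinc F8. Negishi coupling of F8 with 15 (Pd2(dba)3, SPhos, THF, rt → 50 °C) comes back to the route at 16.

**Further compounds**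

F1 | step 13 | 5-bromo-7-methoxy-8-(methoxymethoxy)-2,2-dimethyl-2H-chromene | COCOc1c(OC)cc(Br)c2C=CC(C)(C)Oc12
F2 | step 13 | 2-[7-methoxy-8-(methoxymethoxy)-2,2-dimethyl-2H-chromen-5-yl]-4,4,5,5-tetramethyl-1,3,2-dioxaborolane | COCOc1c(OC)cc(B3OC(C)(C)C(C)(C)O3)c2C=CC(C)(C)Oc12
F3 | step 13 | 3-[7-methoxy-8-(methoxymethoxy)-2,2-dimethyl-2H-chromen-5-yl]-7-(methoxymethoxy)chromen-4-one | COCOc1ccc2c(c1)occ(-c1cc(OC)c(OCOC)c3OC(C)(C)C=Cc13)c2=O
F4 | step 12 | tert-butyl-[3-bromo-5-methoxy-6-(methoxymethoxy)-2-(3-methylbut-2-enyl)phenoxy]dimethylsilane | COCOc1c(OC)cc(Br)c(CC=C(C)C)c1O[Si](C)(C)C(C)(C)C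
F5 | step 12 | tert-butyl-[3-methoxy-2-(methoxymethoxy)-6-(3-methylbut-2-enyl)-5-(4,4,5,5-tetramethyl-1,3,2-dioxaborolan-2-yl)phenoxy]dimethylsilane | COCOc1c(OC)cc(B2OC(C)(C)C(C)(C)O2)c(CC=C(C)C)c1O[Si](C)(C)C(C)(C)C
F6 | step 12 | 3-[3-(tert-butyldimethylsilyloxy)-5-methoxy-4-(methoxymethoxy)-2-(3-methylbut-2-enyl)phenyl]-7-(methoxymethoxy)chromen-4-one | COCOc1ccc2c(c1)occ(-c1cc(OC)c(OCOC)c(O[Si](C)(C)C(C)(C)C)c1CC=C(C)C)c2=O
F7 | step 12 | 3-[3-(tert-butyldimethylsilyloxy)-4-hydroxy-5-methoxy-2-(3-methylbut-2-enyl)phenyl]-7-hydroxychromen-4-one | CC(C)=CCc1c(-c2coc3cc(O)ccc3c2=O)cc(OC)c(O)c1O[Si](C)(C)C(C)(C)C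
F8 | step 11 | chloro[5-methoxy-3,4-bis(methoxymethoxy)-2-(3-methylbut-2-enyl)phenyl]zinc | COCOc1c(OC)cc([Zn]Cl)c(CC=C(C)C)c1OCOC
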